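The spiro acetal–lactone is cut into a chromene hydroxyquinone and a caged hydroxy acid, joined at the end by esterification and oxa-Michael ring closure. The cage's bridgehead α-ketol, C7(OH)–C6(=O), lies in the saturated ring C5–C6–C7–C21–C22–C10a. This ring is first built one carbon short, as the cyclopentane C5–C6–C21–C22–C10a of a 2-oxabicyclo[2.2.1]heptane that carries C6–OH and the acyl carbon C7 in a bicyclo[3.2.1]octanone. An acyloin (α-ketol) shift of C21 from C6 to C7 then expands it, releases the oxanorbornane strain and creates the bridgehead carbinol of the bicyclo[2.2.2]octane cage in one operation.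

Key step: step 10

Atom labels (xanthone-type, kept in all intermediates): C5 (quaternary, ether O and prenyl), C6 (cage ketone), C7 (bridgehead carbinol), C8 (=CH), C8a (=C–CO), C10a (bridgehead carbon bearing the acetal oxygen), C21 (CH2), C22 (CH), C23 (CMe2).
Assumption 1: (S)-BINAP is written in step 4 on the assumption that it gives the (2S,4S) adduct 7; if the sense of induction were opposite, (R)-BINAP would be used.
Assumption 2: the configurations at the spiro acetal carbon and at the neighbouring CH(prenyl) carbon of the target are taken to be the thermodynamically preferred ones, reached in step 20 by reversible oxa-Michael addition and enolisation.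

Step 1
Reactants: 1 cyclopentane-1,3-dione; 2 allyl methyl carbonate
Product: 3 2-allylcyclopentane-1,3-dione
Conditions: Pd(PPh3)4 (2 mol %), THF, rt; 1 in excess
Reagents that add atoms: none
Why: Tsuji–Trost allylation, in which methoxide released from the carbonate deprotonates the acidic dione and the soft enolate attacks the π-allylpalladium complex at carbon, an excess of 1 limiting double allylation.

Step 2
Reactants: 3 2-allylcyclopentane-1,3-dione
Product: 4 2-allyl-2-hydroxycyclopentane-1,3-dione
Conditions: dimethyldioxirane, acetone, 0 °C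
Reagents that add atoms: dimethyldioxirane CC1(C)OO1
Why: Enol oxidation of the Rubottom type: the enol of 3 should be epoxidised far faster than the monosubstituted alkene and open to the tertiary α-hydroxy dione, whose new carbon is not yet stereogenic.

Step 3
Reactants: 4 2-allyl-2-hydroxycyclopentane-1,3-dione
Product: 5 2-allyl-2-hydroxycyclopent-4-ene-1,3-dione
Conditions: 2-iodoxybenzoic acid (IBX), DMSO, 70 °C
Reagents that add atoms: none
Why: Dehydrogenation of a ketone to an enone by the hypervalent iodine oxidant through the enol; only C21 and C22 carry hydrogens, so the prochiral ene-dione should form.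

Step 4
Reactants: 5 2-allyl-2-hydroxycyclopent-4-ene-1,3-dione; 6 isopropenylboronic acid pinacol ester
Product: 7 (2S,4S)-2-allyl-2-hydroxy-4-(prop-1-en-2-yl)cyclopentane-1,3-dione
Conditions: [Rh(OH)(cod)]2 (2.5 mol %), (S)-BINAP (6 mol %), 1,4-dioxane/H2O 10:1, 35 °C
Reagents that add atoms: none
Why: Hayashi–Miyaura conjugate addition: the alkenylrhodium species should add to the ring face opposite the larger allyl group (cis to the small hydroxyl), and the chiral bisphosphine selects between the two enantiotopic alkene carbons, which sets C22 and makes the quaternary C5 stereogenic.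

Step 5
Reactants: 7 (2S,4S)-2-allyl-2-hydroxy-4-(prop-1-en-2-yl)cyclopentane-1,3-dione
Product: 9 (1S,4S)-1-allyl-3,3-dimethyl-2-oxabicyclo[2.2.1]heptane-6,7-dione, via alkylmercury trifluoroacetate 8 (not isolated)
Conditions: Hg(OCOCF3)2, CH2Cl2, 0 °C; then Bu3SnH, 0 °C → rt
Reagents that add atoms: none
Why: Intramolecular alkoxymercuration (Markovnikov, 5-exo) of the 1,1-disubstituted alkene by the cis tertiary hydroxyl, then radical demercuration by the tin hydride, which leaves the ketones untouched; the allyl group has no productive mode of closure and only the cis isomer can cyclise, so C5 and C22 keep the configuration set in step 4.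

Step 6
Reactants: 9 (1S,4S)-1-allyl-3,3-dimethyl-2-oxabicyclo[2.2.1]heptane-6,7-dione; 10 2-methylbut-2-ene
Product: 11 (1S,4S)-3,3-dimethyl-1-(3-methylbut-2-en-1-yl)-2-oxabicyclo[2.2.1]heptane-6,7-dione
Conditions: RuCl2(H2IMes)(PCy3)(=CHPh) (second-generation Grubbs catalyst, 5 mol %), CH2Cl2/10 (excess), 40 °C
Reagents that add atoms: none
Why: Olefin cross-metathesis of the terminal allyl group with excess 2-methylbut-2-ene turns allyl into prenyl; no other alkene is present.

Step 7
Reactants: 11 (1S,4S)-3,3-dimethyl-1-(3-methylbut-2-en-1-yl)-2-oxabicyclo[2.2.1]heptane-6,7-dione; 12 methyl 4,4-dimethoxybutanoate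
Product: 15 methyl 4,4-dimethoxy-2-[(1R,4S,7S)-3,3-dimethyl-1-(3-methylbut-2-en-1-yl)-6-oxo-7-(triethylsilyloxy)-2-oxabicyclo[2.2.1]heptan-7-yl]butanoate, via lithium enolate 13 (not isolated), via lithium aldolate 14 (not isolated)
Conditions: 12, LiN(i-Pr)2, THF, −78 °C; then 11; then Et3SiOTf, −78 → −20 °C
Reagents that add atoms: triethylsilyl trifluoromethanesulfonate CC[Si](CC)(CC)OS(=O)(=O)C(F)(F)F
Why: Aldol addition of the ester enolate to the non-enolisable, angle-strained bridging ketone C10a, expected to be the more electrophilic carbonyl and attacked from the side of the C6–C21 bridge (away from the gem-dimethyl ether bridge) so that the new chain lies syn to C6; silylation of the cold aldolate blocks retro-aldol opening, and the C8a epimers are removed in step 11.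

Step 8
Reactants: 15 aldol adduct triethylsilyl ether
Product: 16 methyl 4-oxo-2-[(1R,4S,7S)-3,3-dimethyl-1-(3-methylbut-2-en-1-yl)-6-oxo-7-(triethylsilyloxy)-2-oxabicyclo[2.2.1]heptan-7-yl]butanoate
Conditions: pyridinium p-toluenesulfonate (0.2 equiv), acetone/H2O 9:1, 50 °C
Reagents that add atoms: water O
Why: Mild acid-catalysed acetal hydrolysis, which the tertiary triethylsilyl ether and the prenyl group should survive.

Step 9
Reactants: 16 keto aldehyde
Product: 17 bicyclo[3.2.1]octanone acyloin (C6–OH and C7=O)
Conditions: 3-benzyl-5-(2-hydroxyethyl)-4-methylthiazolium chloride (20 mol %), DBU (0.5 equiv), t-BuOH, 40 °C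
Reagents that add atoms: none
Why: Intramolecular crossed benzoin reaction under N-heterocyclic carbene catalysis: the Breslow intermediate of the aldehyde adds to the C6 ketone and closes the ring C6–C7–C8–C8a–C10a–C5, the tether held syn on C10a reaching only the exo face of C6, which sets the C6 carbinol.

Step 10
Reactants: 17 bicyclo[3.2.1]octanone acyloin (C6–OH and C7=O)
Product: 18 caged bicyclo[2.2.2]octanone α-ketol (C7–OH and C6=O)
Conditions: Al(Ot-Bu)3 (0.3 equiv), toluene, 80 °C
Reagents that add atoms: none
Why: Aluminium chelates the C6 hydroxyl and the C7 carbonyl, which are held syn-periplanar in the rigid bicyclo[3.2.1]octanone, and C21 shifts suprafacially from C6 to C7 while the C6 alkoxide collapses to the ketone: an α-ketol (acyloin) rearrangement, the reaction type of the D-homoannulation of 17-hydroxy-20-keto steroids and of bicyclo[3.2.1]/[2.2.2] acyloin interconversions. No ring is closed from an open chain; the cyclopentane C5–C6–C21–C22–C10a becomes the cyclohexanone C5–C6–C7–C21–C22–C10a by one-carbon ring expansion, which turns the bicyclo[3.2.1]octane into the bicyclo[2.2.2]octane cage. The only new stereocenter, C7, is set by the substrate, because C21 can bond only to the carbonyl face on which it already lies, so the hydroxyl ends at the bridgehead; the C6 stereocenter is lost. The step needs migration of C21 and not of C5, and an equilibrium on the product side: the C6–C21 bond is the pseudo-axial bond best aligned with the C7 π* orbital, C5 is a congested oxygen-bearing quaternary carbon, and the shift of C21 removes the strained 2-oxabicyclo[2.2.1]heptane and the three contiguous fully substituted carbons C6–C5–C10a. The silyl ether on the C10a oxygen blocks retro-aldol cleavage, the saturated C8–C8a bond means no enone conjugation is lost, and the tert-butoxide cannot reduce the ketone.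

Step 11
Reactants: 18 caged bicyclo[2.2.2]octanone α-ketol
Product: 21 caged enoate methyl ester (C8=C8a), via phenylselenide 19 (not isolated), via selenoxide 20 (not isolated)
Conditions: LiN(i-Pr)2 (2.2 equiv), THF, −78 °C; PhSeBr; then 30% H2O2, pyridine, CH2Cl2, 0 °C → rt
Reagents that add atoms: none
Why: Selenenylation of the ester enolate at C8a and selenoxide syn-elimination toward C8, the only neighbour with hydrogens, should give the C8=C8a enoate and remove the C8a stereocenter; the C6 ketone has no α-hydrogen.

Step 12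
Reactants: 21 caged enoate methyl ester
Product: 22 caged enoic acid (C10a–OSiEt3)
Conditions: Me3SnOH, 1,2-dichloroethane, 80 °C; then 1 M HCl
Reagents that add atoms: trimethyltin hydroxide C[Sn](C)(C)O
Why: Mild methyl ester hydrolysis with trimethyltin hydroxide, chosen to spare the α-ketol, the silyl ether and the enoate.

Step 13
Reactants: 23 2-hydroxy-4,6-dimethoxybenzaldehyde
Product: 24 3,5-dimethoxybenzene-1,2-diol
Conditions: 30% H2O2, 2 M NaOH, THF/H2O, 0 °C → rt; then 1 M HCl
Reagents that add atoms: hydrogen peroxide OO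
Why: Dakin oxidation: hydroperoxide adds to the aldehyde, the electron-rich aryl group migrates to oxygen and the formate is hydrolysed to the catechol.

Step 14
Reactants: 24 3,5-dimethoxybenzene-1,2-diol; 25 3-methylbut-2-enal
Product: 26 5,7-dimethoxy-2,2-dimethyl-2H-chromen-8-ol
Conditions: ethylenediammonium diacetate (20 mol %), xylene, 140 °C
Reagents that add atoms: none
Why: Condensation of the enal at the only carbon ortho to a hydroxyl, loss of water to the ortho-quinone methide and oxa-6π electrocyclisation should give the 2,2-dimethyl-2H-chromene with the central hydroxyl left free.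

Step 15
Reactants: 26 5,7-dimethoxy-2,2-dimethyl-2H-chromen-8-ol
Product: 27 5,7,8-trimethoxy-2,2-dimethyl-2H-chromene
Conditions: MeI, K2CO3, acetone, reflux
Reagents that add atoms: iodomethane CI
Why: Williamson O-methylation of the remaining phenol.

Step 16
Reactants: 27 5,7,8-trimethoxy-2,2-dimethyl-2H-chromene; 28 1-bromo-3-methylbut-2-ene
Product: 30 5,7,8-trimethoxy-2,2-dimethyl-6-(3-methylbut-2-en-1-yl)-2H-chromene, via aryllithium 29 (not isolated)
Conditions: n-BuLi, THF, 0 °C; CuBr·SMe2 (10 mol %); 28, −78 °C → rt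
Reagents that add atoms: none
Why: Directed ortho-lithiation at the only aromatic C–H, flanked by two methoxy groups, then copper-catalysed allylic substitution at the primary carbon of prenyl bromide.

Step 17
Reactants: 30 5,7,8-trimethoxy-2,2-dimethyl-6-(3-methylbut-2-en-1-yl)-2H-chromene
Product: 31 7-methoxy-2,2-dimethyl-6-(3-methylbut-2-en-1-yl)-2H-chromene-5,8-dione
Conditions: (NH4)2Ce(NO3)6 (ceric ammonium nitrate), MeCN/H2O, 0 °C
Reagents that add atoms: water O
Why: Oxidative demethylation of the para-dimethoxy arene to the para-quinone, the third methoxy group staying as a vinylogous ester.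

Step 18
Reactants: 31 7-methoxy-2,2-dimethyl-6-(3-methylbut-2-en-1-yl)-2H-chromene-5,8-dione
Product: 32 7-hydroxy-2,2-dimethyl-6-(3-methylbut-2-en-1-yl)-2H-chromene-5,8-dione
Conditions: 1 M NaOH, THF/H2O, 0 °C; then 1 M HCl
Reagents that add atoms: sodium hydroxide [Na+].[OH-]
Why: Addition–elimination of hydroxide at the methoxy-bearing quinone carbon (vinylogous ester hydrolysis) gives the hydroxyquinone.

Step 19
Reactants: 22 caged enoic acid (C10a–OSiEt3); 32 7-hydroxy-2,2-dimethyl-6-(3-methylbut-2-en-1-yl)-2H-chromene-5,8-dione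
Product: 33 acyloxyquinone ester
Conditions: N,N′-dicyclohexylcarbodiimide, 4-(dimethylamino)pyridine (cat.), CH2Cl2, 0 °C → rt
Reagents that add atoms: none
Why: Steglich esterification of the acidic hydroxyquinone oxygen with the carbodiimide-activated acid; the C10a oxygen is silylated and the hindered bridgehead C7 hydroxyl is held trans to the acid across C8=C8a.

Step 20
Reactants: 33 acyloxyquinone ester
Product: 35 target CNP0222516.1, via hydroxy ester 34 (not isolated)
Conditions: HF·pyridine, pyridine, THF, 0 °C → rt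
Reagents that add atoms: none
Why: Desilylation frees the C10a hydroxyl, which adds to the acyloxy-bearing quinone carbon (6-exo-trig oxa-Michael addition) to close the spiro 1,3-dioxan-4-one, and the enol ketonises to put hydrogen on the prenyl-bearing carbon; both new stereocenters are expected under thermodynamic control, with the prenyl group on the face away from the cage.

Compound list
1 | cyclopentane-1,3-dione | O=C1CCC(=O)C1 | starting material
2 | allyl methyl carbonate | COC(=O)OCC=C | starting material
3 | 2-allylcyclopentane-1,3-dione (drawn as diketone, largely enolised) | C=CCC1C(=O)CCC1=O | intermediate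
4 | 2-allyl-2-hydroxycyclopentane-1,3-dione | C=CCC1(O)C(=O)CCC1=O | intermediate
5 | 2-allyl-2-hydroxycyclopent-4-ene-1,3-dione (prochiral) | C=CCC1(O)C(=O)C=CC1=O | intermediate
6 | isopropenylboronic acid pinacol ester | CC(=C)B1OC(C)(C)C(C)(C)O1 | starting material
7 | (2S,4S)-2-allyl-2-hydroxy-4-(prop-1-en-2-yl)cyclopentane-1,3-dione (hydroxyl and isopropenyl cis) | C=CC[C@]1(O)C(=O)C[C@@H](C(C)=C)C1=O | intermediate
8 | alkylmercury trifluoroacetate: 9 with one C23 methyl as CH2HgOCOCF3 (either configuration at C23) | O=C1C[C@H]2C(C)(C[Hg]OC(=O)C(F)(F)F)O[C@]1(CC=C)C2=O | intermediate (not isolated)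
9 | (1S,4S)-1-allyl-3,3-dimethyl-2-oxabicyclo[2.2.1]heptane-6,7-dione | O=C1C[C@H]2C(C)(C)O[C@]1(CC=C)C2=O | intermediate
10 | 2-methylbut-2-ene | CC=C(C)C | starting material
11 | (1S,4S)-3,3-dimethyl-1-(3-methylbut-2-en-1-yl)-2-oxabicyclo[2.2.1]heptane-6,7-dione | O=C1C[C@H]2C(C)(C)O[C@]1(CC=C(C)C)C2=O | intermediate
12 | methyl 4,4-dimethoxybutanoate | COC(=O)CCC(OC)OC | starting material
13 | lithium enolate of 12 | [Li+].COC([O-])=CCC(OC)OC | intermediate (not isolated)
14 | lithium aldolate: adduct of 13 at the bridging ketone C10a of 11 (C8a epimers) | O=C1C[C@H]2C(C)(C)O[C@]1(CC=C(C)C)[C@@]2([O-])C(CC(OC)OC)C(=O)OC.[Li+] | intermediate (not isolated)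
15 | methyl 4,4-dimethoxy-2-[(1R,4S,7S)-3,3-dimethyl-1-(3-methylbut-2-en-1-yl)-6-oxo-7-(triethylsilyloxy)-2-oxabicyclo[2.2.1]heptan-7-yl]butanoate (chain syn to the C6–C21 bridge; C8a epimers) | O=C1C[C@H]2C(C)(C)O[C@]1(CC=C(C)C)[C@@]2(O[Si](CC)(CC)CC)C(CC(OC)OC)C(=O)OC | intermediate
16 | methyl 4-oxo-2-[(1R,4S,7S)-3,3-dimethyl-1-(3-methylbut-2-en-1-yl)-6-oxo-7-(triethylsilyloxy)-2-oxabicyclo[2.2.1]heptan-7-yl]butanoate (C8a epimers) | O=C1C[C@H]2C(C)(C)O[C@]1(CC=C(C)C)[C@@]2(O[Si](CC)(CC)CC)C(CC=O)C(=O)OC | intermediate
17 | methyl 6-hydroxy-9,9-dimethyl-7-(3-methylbut-2-en-1-yl)-5-oxo-2-(triethylsilyloxy)-8-oxatricyclo[4.3.1.0(2,7)]decane-3-carboxylate: bicyclo[3.2.1]octanone acyloin with C6–OH, C7=O, 2-oxabicyclo[2.2.1]heptane unit, configuration as in the SMILES, C8a epimers | COC(=O)C1CC(=O)[C@]2(O)C[C@H]3C(C)(C)O[C@]2(CC=C(C)C)[C@@]13O[Si](CC)(CC)CC | intermediate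
18 | methyl 1-hydroxy-5,5-dimethyl-3-(3-methylbut-2-en-1-yl)-2-oxo-7-(triethylsilyloxy)-4-oxatricyclo[4.3.1.0(3,7)]decane-8-carboxylate: caged α-ketol with C7–OH, C6=O, cage configuration as in the target, C8a epimers | COC(=O)C1C[C@]3(O)C[C@H]4C(C)(C)O[C@@](CC=C(C)C)(C3=O)[C@@]14O[Si](CC)(CC)CC | intermediate
19 | 18 with phenylseleno group at C8a | COC(=O)C1([Se]c2ccccc2)C[C@]3(O)C[C@H]4C(C)(C)O[C@@](CC=C(C)C)(C3=O)[C@@]14O[Si](CC)(CC)CC | intermediate (not isolated)
20 | selenoxide of 19 | COC(=O)C1([Se](=O)c2ccccc2)C[C@]3(O)C[C@H]4C(C)(C)O[C@@](CC=C(C)C)(C3=O)[C@@]14O[Si](CC)(CC)CC | intermediate (not isolated)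
21 | methyl 1-hydroxy-5,5-dimethyl-3-(3-methylbut-2-en-1-yl)-2-oxo-7-(triethylsilyloxy)-4-oxatricyclo[4.3.1.0(3,7)]dec-8-ene-8-carboxylate, cage configuration as in the target | COC(=O)C1=C[C@]3(O)C[C@H]4C(C)(C)O[C@@](CC=C(C)C)(C3=O)[C@@]14O[Si](CC)(CC)CC | intermediate
22 | 1-hydroxy-5,5-dimethyl-3-(3-methylbut-2-en-1-yl)-2-oxo-7-(triethylsilyloxy)-4-oxatricyclo[4.3.1.0(3,7)]dec-8-ene-8-carboxylic acid, cage configuration as in the target | OC(=O)C1=C[C@]3(O)C[C@H]4C(C)(C)O[C@@](CC=C(C)C)(C3=O)[C@@]14O[Si](CC)(CC)CC | intermediate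
23 | 2-hydroxy-4,6-dimethoxybenzaldehyde | O=Cc1c(O)cc(OC)cc1OC | starting material
24 | 3,5-dimethoxybenzene-1,2-diol | COc1cc(O)c(O)c(OC)c1 | intermediate
25 | 3-methylbut-2-enal | CC(C)=CC=O | starting material
26 | 5,7-dimethoxy-2,2-dimethyl-2H-chromen-8-ol | COc1cc(OC)c2c(c1O)OC(C)(C)C=C2 | intermediate
27 | 5,7,8-trimethoxy-2,2-dimethyl-2H-chromene | COc1cc(OC)c2c(c1OC)OC(C)(C)C=C2 | intermediate
28 | 1-bromo-3-methylbut-2-ene (prenyl bromide) | CC(C)=CCBr | starting material
29 | 6-lithio-5,7,8-trimethoxy-2,2-dimethyl-2H-chromene | COc1c([Li])c(OC)c2c(c1OC)OC(C)(C)C=C2 | intermediate (not isolated)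
30 | 5,7,8-trimethoxy-2,2-dimethyl-6-(3-methylbut-2-en-1-yl)-2H-chromene | COc1c(CC=C(C)C)c(OC)c2c(c1OC)OC(C)(C)C=C2 | intermediate
31 | 7-methoxy-2,2-dimethyl-6-(3-methylbut-2-en-1-yl)-2H-chromene-5,8-dione | CC(C)=CCC1=C(OC)C(=O)C2=C(C1=O)C=CC(C)(C)O2 | intermediate
32 | 7-hydroxy-2,2-dimethyl-6-(3-methylbut-2-en-1-yl)-2H-chromene-5,8-dione | CC(C)=CCC1=C(O)C(=O)C2=C(C1=O)C=CC(C)(C)O2 | intermediate
33 | ester of acid 22 with the C7 oxygen of hydroxyquinone 32 (C10a–OSiEt3) | CC(C)=CCC1=C(OC(=O)C2=C[C@]3(O)C[C@H]4C(C)(C)O[C@@](CC=C(C)C)(C3=O)[C@@]24O[Si](CC)(CC)CC)C(=O)C2=C(C1=O)C=CC(C)(C)O2 | intermediate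
34 | 33 with free C10a hydroxyl | CC(C)=CCC1=C(OC(=O)C2=C[C@]3(O)C[C@H]4C(C)(C)O[C@@](CC=C(C)C)(C3=O)[C@@]24O)C(=O)C2=C(C1=O)C=CC(C)(C)O2 | intermediate (not isolated)
35 | CNP0222516.1 | CC(C)=CC[C@H]1C(=O)C2=C(OC(C)(C)C=C2)C(=O)[C@@]12OC(=O)C1=C[C@]3(O)C[C@H]4C(C)(C)O[C@@](CC=C(C)C)(C3=O)[C@@]14O2 | target

Total step count: 20. Longest linear sequence: 14 steps (steps 1–12, 19 and 20); the hydroxyquinone 32 is made in 6 steps (13–18).

Steps most likely to fail

Step 10 (key step). The bridging quaternary carbon C5 might migrate instead of C21, or the equilibrium might stay on the side of the bicyclo[3.2.1]octane. The fallback sets out from 16 and returns at 18, and still expands the five-membered ring, through a cyclopropane-1,2-diol. DBU in CH2Cl2 would make the C6-ketone enolate (C21) add to the aldehyde, closing the ring C21–C7–C8–C8a–C10a–C22 to give the β-hydroxy ketone F1. Dess–Martin periodinane would oxidise it to the 1,3-diketone F2. SmI2 (THF, −78 °C) would couple the two carbonyl carbons, a pinacol-type ketyl coupling known for 1,3-diketones, to the cyclopropane-1,2-diol F3. With K2CO3 in methanol the cyclopropanol should open at the C6–C21 bond, the one that releases both the three-membered ring and the oxanorbornane, to give 18. The diol can open only toward 17 or 18, so migration of C5 is excluded.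

Step 7. The enolate might add to or enolise the C6 ketone, or the lithium aldolate might undergo retro-aldol cleavage of the strained β-diketone before it is silylated. The fallback sets out from 11 and returns at 16. LiN(SiMe3)2 and Me3SiCl (THF, −78 °C) would convert the only enolisable carbonyl, the C6 ketone, into the trimethylsilyl enol ether F4, which leaves the bridging ketone as the single electrophile. Addition of enolate 13 and trapping with Et3SiOTf as in step 7 would give the aldol adduct F5. The hydrolysis of step 8 would then cleave the enol ether together with the acetal to give 16.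

Step 5. The strained ring closure might reverse, or the liberated acid might move the isopropenyl double bond into conjugation with the ketone. The fallback goes from 7 directly to 9 by hydrogen-atom-transfer hydroalkoxylation: Co(salen) (C16H14CoN2O2, divalent cobalt) as catalyst, N-fluoro-2,4,6-trimethylpyridinium tetrafluoroborate and PhSiH3 in CH2Cl2 at 0 °C. Hydrogen-atom transfer to the isopropenyl CH2 gives the tertiary radical, which is oxidised to the cation and captured by the cis hydroxyl under neutral, irreversible conditions; the monosubstituted allyl group reacts much more slowly. This fallback makes no new compound (F0).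

Further compounds
F1 | step 10 | β-hydroxy ketone from aldol closure of C21 onto the aldehyde carbon C7 of 16 (C7 and C8a epimers) | COC(=O)C1CC(O)[C@H]2C(=O)[C@]3(CC=C(C)C)OC(C)(C)[C@H]2[C@]13O[Si](CC)(CC)CC
F2 | step 10 | 1,3-diketone with C6=O and C7=O flanking C21 (C8a epimers) | COC(=O)C1CC(=O)[C@H]2C(=O)[C@]3(CC=C(C)C)OC(C)(C)[C@H]2[C@]13O[Si](CC)(CC)CC
F3 | step 10 | cyclopropane-1,2-diol with ring C6–C7–C21 and hydroxyls on C6 and C7 (C8a epimers) | COC(=O)C1C[C@]2(O)[C@H]3[C@]2(O)[C@]4(CC=C(C)C)OC(C)(C)[C@H]3[C@]14O[Si](CC)(CC)CC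
F4 | step 7 | trimethylsilyl enol ether of the C6 ketone of 11 | C[Si](C)(C)OC1=C[C@H]2C(C)(C)O[C@]1(CC=C(C)C)C2=O
F5 | step 7 | aldol adduct of 13 to F4 as C10a triethylsilyl ether (C8a epimers) | C[Si](C)(C)OC1=C[C@H]2C(C)(C)O[C@]1(CC=C(C)C)[C@@]2(O[Si](CC)(CC)CC)C(CC(OC)OC)C(=O)OC
F0 | step 5 | none | none
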